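**Retrosynthetic overview**

1. The only strategic cut is the biaryl bond C3'–C8''. Locants with no or one prime belong to the apigenin half, those with two or three primes to the 7''-O-methyl half. The cut gives two intact flavones, apigenin and genkwanin, the monomers the plant is presumed to join by oxidative phenol coupling. No ring is formed in the route: all six rings are bought with the two flavones.
2. Enabling feature: C3' is the ortho carbon of the free 4'-OH of ring B, whose para carbon C1' is blocked by C2, so two-electron oxidation of this phenol makes C3' electrophilic. C8'' is the CH of the phloroglucinol-type ring A lying between 7''-OMe and O1'' and para to O5'', the most nucleophilic CH of the other half.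
3. Shaping of the partners: a benzyl carbonate on O7 switches off ring A of the phenol partner as a nucleophile. Benzyl ethers on O5'' and O4''' leave the nucleophile without an oxidisable phenol and steer attack to C8'' instead of C6''.
4. Order: one protection on each monomer (steps 1 and 2), dehydrogenative cross-coupling with PhI(OAc)2 in a fluoroalcohol (step 3), one hydrogenolysis that removes all three benzyl-type groups (step 4).

Key step: step 3

Assumption: apigenin and genkwanin are taken as purchased flavones, and the C3'–C8'' axis, whose ortho groups are only OH, OMe and a ring oxygen, is treated as freely rotating because the target is drawn without axial configuration.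

**Route**

Step 1
Reactants: 1 apigenin [5,7-dihydroxy-2-(4-hydroxyphenyl)-4H-chromen-4-one]
Product: 2 7-O-benzyloxycarbonylapigenin [benzyl 5-hydroxy-2-(4-hydroxyphenyl)-4-oxo-4H-chromen-7-yl carbonate]
Conditions: CbzCl (1.0 equiv), K2CO3 (1.0 equiv), DMF, −10 to 0 °C
Reagents that add atoms: benzyl chloroformate O=C(Cl)OCc1ccccc1
Why: Chemoselective O-acylation of a phenoxide (carbonate formation of the Schotten–Baumann type): the 7-OH, a vinylogous acid conjugated with C4=O, is the most acidic of the three phenols, so one equivalent of base should generate mainly the 7-phenoxide, which takes up the single equivalent of chloroformate at low temperature while the 4'-OH stays free and the chelated 5-OH is inert.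

Step 2
Reactants: 3 genkwanin [5-hydroxy-2-(4-hydroxyphenyl)-7-methoxy-4H-chromen-4-one]
Product: 4 5,4'-di-O-benzylgenkwanin [5-(benzyloxy)-2-[4-(benzyloxy)phenyl]-7-methoxy-4H-chromen-4-one]
Conditions: BnBr (3 equiv), K2CO3 (4 equiv), Bu4NI (0.1 equiv), DMF, 80 °C
Reagents that add atoms: benzyl bromide BrCc1ccccc1
Why: Williamson ether synthesis: the 4'-phenoxide is alkylated readily and the hydrogen-bonded 5-OH, the only position left, should follow with excess benzyl bromide, iodide catalysis and heat in DMF, the 7-OMe group being inert.

Step 3
Reactants: 2 7-O-benzyloxycarbonylapigenin; 4 5,4'-di-O-benzylgenkwanin (1.5 equiv)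
Product: 7 O7-benzyloxycarbonyl-O5'',O4'''-dibenzyl derivative of the target, via aryloxy-λ3-iodane 5 (not isolated), via ring-B dienone 6 (not isolated)
Conditions: PhI(OAc)2 (1.0 equiv, slow addition), 4 Å MS, (CF3)2CHOH/CH2Cl2 4:1, 0 °C
Reagents that add atoms: none
Why: Proposed new method: ligand exchange of the 4'-OH of 2 (its only phenol that is neither acylated nor chelated) at trivalent iodine should give aryloxy-λ3-iodane 5, which in the ionising and non-nucleophilic fluoroalcohol loses iodobenzene and acetate to a ring-B phenoxenium ion pair that C8 of the trialkoxy ring A of 4 attacks at C3', giving dienone 6, whose tautomerisation to phenol 7 makes the C–C bond formation irreversible whereas addition of acetate or solvent at the blocked para carbon C1' is reversible. The closest known reaction types are the oxidative phenol–arene cross-coupling mediated by hypervalent iodine reagents or an anode in fluorinated alcohols (alkyl- and alkoxyphenols with 1,3,5-trimethoxybenzene-type nucleophiles) and the oxidative dearomatisation of 4'-hydroxyflavones at ring B by trivalent iodine reagents with water as nucleophile, which shows that this acceptor-substituted phenol is oxidised in preference to ring A; what is new is the use of a second flavone as the carbon nucleophile. No ring is closed and no stereocentre is formed, the new axis being taken as freely rotating. The choice of which partner is oxidised and which is the nucleophile is secured by 4 having no free phenol and by the O7 carbonate together with the 5-OH to C4=O hydrogen bond making ring A of 2 a poor nucleophile, so that self-coupling of 2 should be slow. Site selectivity on 2 needs no control because C3' and C5' are equivalent, and on 4 the 5-O-benzyl ether removes the ortho-directing free 5-OH so that C8, flanked only by OMe and the ring oxygen and para to O5, should react in preference to C6, in line with the C8-selective halogenation of 5,7-dialkoxyflavones. A two-electron oxidant is chosen because one-electron oxidation of apigenin-type phenols is prone to radical coupling through C3, and over-oxidation of the more electron-rich product phenol is held back by the excess of 4 and slow addition of one equivalent of oxidant at 0 °C.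

Step 4
Reactants: 7 O7-benzyloxycarbonyl-O5'',O4'''-dibenzyl derivative of the target
Product: 8 target
Conditions: H2 (1 atm), Pd/C (10%), THF/MeOH 1:1, rt
Reagents that add atoms: none
Why: Palladium-catalysed hydrogenolysis cleaves the two aryl benzyl ethers and the benzyl carbonate (the carbonic acid half-ester loses CO2) in one operation, while the aryl methyl ether is inert and the vinylogous-ester C2=C3 bonds of both chromones should survive at 1 atm and room temperature.

**Compound list**

1 | apigenin; 5,7-dihydroxy-2-(4-hydroxyphenyl)-4H-chromen-4-one | O=c1cc(-c2ccc(O)cc2)oc2cc(O)cc(O)c12 | starting material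
2 | 7-O-benzyloxycarbonylapigenin; benzyl 5-hydroxy-2-(4-hydroxyphenyl)-4-oxo-4H-chromen-7-yl carbonate | O=c1cc(-c2ccc(O)cc2)oc2cc(OC(=O)OCc3ccccc3)cc(O)c12 | intermediate
3 | genkwanin; 5-hydroxy-2-(4-hydroxyphenyl)-7-methoxy-4H-chromen-4-one | COc1cc(O)c2c(=O)cc(-c3ccc(O)cc3)oc2c1 | starting material
4 | 5,4'-di-O-benzylgenkwanin; 5-(benzyloxy)-2-[4-(benzyloxy)phenyl]-7-methoxy-4H-chromen-4-one | COc1cc(OCc2ccccc2)c2c(=O)cc(-c3ccc(OCc4ccccc4)cc3)oc2c1 | intermediate
5 | aryloxy-λ3-iodane: compound 2 bound through O4' to iodine that also carries phenyl and acetate | O=c1cc(-c2ccc(OI(c3ccccc3)OC(C)=O)cc2)oc2cc(OC(=O)OCc3ccccc3)cc(O)c12 | intermediate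
6 | ring-B dienone: keto tautomer of 7, ring B being a cyclohexa-2,4-dien-1-one with C4'=O and an sp3 C3'–H that carries the C8'' flavone (racemic, transient) | O=C1C=CC(c2cc(=O)c3c(O)cc(OC(=O)OCc4ccccc4)cc3o2)=CC1c1c(OC)cc(OCc2ccccc2)c2c(=O)cc(-c3ccc(OCc4ccccc4)cc3)oc12 | intermediate
7 | O7-benzyloxycarbonyl-O5'',O4'''-dibenzyl derivative of the target; the target with a benzyl carbonate on O7, benzyl ethers on O5'' and O4''', free 5-OH and 4'-OH | COc1cc(OCc2ccccc2)c2c(=O)cc(-c3ccc(OCc4ccccc4)cc3)oc2c1-c1cc(-c2cc(=O)c3c(O)cc(OC(=O)OCc4ccccc4)cc3o2)ccc1O | intermediate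
8 | target | COc1cc(O)c2c(=O)cc(-c3ccc(O)cc3)oc2c1-c1cc(-c2cc(=O)c3c(O)cc(O)cc3o2)ccc1O | target

**Step count and risks**

Total step count: 4 (steps 1 and 2 are parallel single protections).
Longest linear sequence: 3 steps (1 → 2 → 7 → 8, or 3 → 4 → 7 → 8).

Steps most likely to fail:

1. Step 3 (proposed new method). What may go wrong:
- the ring-B cation may be captured irreversibly by oxygen nucleophiles at C1' (dearomatisation);
- the iodophenyl ligand may be transferred to C3';
- the product phenol may be oxidised further;
- attack may occur through C6'' instead of C8''.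

Fallback with known chemistry, a Suzuki–Miyaura union of two pre-functionalised flavones, setting out from 4 and coming back to the route at 8. Electrophilic iodination of 4 (NIS, TFA 0.2 equiv, MeCN, rt; C8-selective for 5,7-dialkoxyflavones) gives 8-iodo-5,4'-di-O-benzylgenkwanin F1. The boron partner is assembled de novo from purchased 1-[2,4-bis(benzyloxy)-6-hydroxyphenyl]ethanone and purchased 4-(benzyloxy)-3-bromobenzaldehyde. Claisen–Schmidt condensation (KOH, EtOH, rt) gives (E)-4,4',6'-tris(benzyloxy)-3-bromo-2'-hydroxychalcone F2. Oxidative cyclisation (iodine 0.1 equiv, DMSO, 130 °C) gives 3'-bromo-5,7,4'-tri-O-benzylapigenin F3. Miyaura borylation (B2pin2, Pd(dppf)Cl2, KOAc, dioxane, 90 °C) gives 5,7,4'-tri-O-benzylapigenin-3'-boronic acid pinacol ester F4. Cross-coupling of F1 with F4 (Pd(PPh3)4, K2CO3, DMF/H2O, 90 °C), a coupling type established for 8-iodoflavones and flavone-3'-boronates, gives the penta-O-benzyl derivative of the target, F5. Hydrogenolysis under the conditions of step 4 then delivers 8.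

2. Step 1. What may go wrong: insufficient discrimination between the 7-OH and the 4'-OH during acylation, leading to double acylation or acylation at the wrong oxygen.

Fallback that moves the selectivity from a protection to a deprotection, setting out from 1 and coming back at 2. Silylation of both reactive phenols (TBSCl, imidazole, DMF, rt; the chelated 5-OH stays free) gives 7,4'-bis-O-TBS-apigenin F6. The silyl ether of the more acidic 7-OH, the better leaving group, is cleaved selectively (K2CO3, MeOH/THF, 0 °C) to 4'-O-TBS-apigenin F7. Acylation of the only reactive phenol left (CbzCl, iPr2NEt, CH2Cl2, 0 °C) gives 7-O-benzyloxycarbonyl-4'-O-TBS-apigenin F8. HF·pyridine (THF, 0 °C) removes the silyl ether without touching the carbonate and returns 2.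

3. Step 4. What may go wrong: over-reduction of the chromone C2=C3 bonds, or stalling of the hydrogenolysis through low solubility of partly deprotected biflavones or catalyst poisoning.

Fallback by Lewis-acid dealkylation instead of hydrogenation, setting out from 7 and coming back at 8 with no new compound. BCl3 (excess) with pentamethylbenzene as benzyl-cation scavenger (CH2Cl2, −78 to 0 °C, then MeOH quench) should cleave both benzyl ethers and the benzyl carbonate, whose boron-bound carbonic half-ester decarboxylates on quench. The unchelated 7''-OMe is expected to survive this reagent.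

Further compounds
F1 | step 3 | 8-iodo-5,4'-di-O-benzylgenkwanin; 5-(benzyloxy)-2-[4-(benzyloxy)phenyl]-8-iodo-7-methoxy-4H-chromen-4-one | COc1cc(OCc2ccccc2)c2c(=O)cc(-c3ccc(OCc4ccccc4)cc3)oc2c1I
F2 | step 3 | (2E)-1-[2,4-bis(benzyloxy)-6-hydroxyphenyl]-3-[4-(benzyloxy)-3-bromophenyl]prop-2-en-1-one | O=C(/C=C/c1ccc(OCc2ccccc2)c(Br)c1)c1c(O)cc(OCc2ccccc2)cc1OCc1ccccc1
F3 | step 3 | 3'-bromo-5,7,4'-tri-O-benzylapigenin; 5,7-bis(benzyloxy)-2-[4-(benzyloxy)-3-bromophenyl]-4H-chromen-4-one | O=c1cc(-c2ccc(OCc3ccccc3)c(Br)c2)oc2cc(OCc3ccccc3)cc(OCc3ccccc3)c12
F4 | step 3 | 5,7,4'-tri-O-benzylapigenin-3'-boronic acid pinacol ester | O=c1cc(-c2ccc(OCc3ccccc3)c(B3OC(C)(C)C(C)(C)O3)c2)oc2cc(OCc3ccccc3)cc(OCc3ccccc3)c12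
F5 | step 3 | 5,7,4',5'',4'''-penta-O-benzyl derivative of the target | COc1cc(OCc2ccccc2)c2c(=O)cc(-c3ccc(OCc4ccccc4)cc3)oc2c1-c1cc(-c2cc(=O)c3c(OCc4ccccc4)cc(OCc4ccccc4)cc3o2)ccc1OCc1ccccc1
F6 | step 1 | 7,4'-bis-O-(tert-butyldimethylsilyl)apigenin | O=c1cc(-c2ccc(O[Si](C)(C)C(C)(C)C)cc2)oc2cc(O[Si](C)(C)C(C)(C)C)cc(O)c12
F7 | step 1 | 4'-O-(tert-butyldimethylsilyl)apigenin | O=c1cc(-c2ccc(O[Si](C)(C)C(C)(C)C)cc2)oc2cc(O)cc(O)c12
F8 | step 1 | 7-O-benzyloxycarbonyl-4'-O-(tert-butyldimethylsilyl)apigenin | O=c1cc(-c2ccc(O[Si](C)(C)C(C)(C)C)cc2)oc2cc(OC(=O)OCc3ccccc3)cc(O)c12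
F0 | step 4 | none | none
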